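**Retrosynthetic overview**

1. The last two disconnections are the O‑5 methyl ether of the chromanone (a temporary block, removed with BCl3) and the Ar–CH2–Ar bridge (ortho‑quinone methide from Mannich base 9 plus the only free ring carbon of acylphloroglucinol 13).
2. The key disconnection is O1–C2 and C4–C4a of the pyranone ring, made together by Friedel–Crafts acylation/oxa‑Michael annulation of aminomethyl‑resorcinol 6 with 3‑methylbut‑2‑enoic acid.
3. Enabling feature: in 6 the future C‑4a is the only aromatic C–H, lying between the single free hydroxyl that can close (future O‑1) and the methylated O‑5; the future C‑8 already carries CH2NMe2, which is protonated and inert in acid and later becomes the bridge carbon.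
4. Both benzene rings come from 2‑methylphloroglucinol by the same two moves (C‑carbonylation, then methylation of the OH para to the new carbonyl): formyl for ring B, (R)‑2‑methylbutanoyl (source of the stereocentre) for ring A.
5. Ring order: both benzene rings are purchased intact; the pyranone ring is the only ring formed (step 4).

Key step: step 4

Remark: the side‑chain stereocentre of the target is read as (R) and is taken from commercial (R)‑2‑methylbutanoic acid; aminophenols are written as free bases.

**Route**

Step 1
Reactants: 1 2-methylbenzene-1,3,5-triol (2-methylphloroglucinol)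
Product: 3 2,4,6-trihydroxy-3-methylbenzaldehyde, via aryl iminium chloride 2 (not isolated)
Conditions: POCl3, DMF, EtOAc, 0 °C → rt; then H2O, 70 °C
Reagents that add atoms: N,N-dimethylformamide CN(C)C=O; water O
Why: Vilsmeier–Haack formylation, in which the two free ring positions of 1 are equivalent so only one aldehyde can form, and precipitation of iminium salt 2 should stop a second formylation.

Step 2
Reactants: 3 2,4,6-trihydroxy-3-methylbenzaldehyde
Product: 4 2,6-dihydroxy-4-methoxy-3-methylbenzaldehyde
Conditions: Me2SO4 (1.0 equiv), K2CO3, acetone, 0 °C → rt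
Reagents that add atoms: dimethyl sulfate COS(=O)(=O)OC
Why: Williamson-type O-methylation should take place at the OH para to the formyl group, the most acidic one, while the two ortho hydroxyls are held back by chelation to the carbonyl.

Step 3
Reactants: 4 2,6-dihydroxy-4-methoxy-3-methylbenzaldehyde
Product: 6 2-[(dimethylamino)methyl]-5-methoxy-4-methylbenzene-1,3-diol, via iminium phenolate 5 (not isolated)
Conditions: Me2NH (2 M in THF), NaBH(OAc)3, AcOH, THF, 0 °C → rt; work-up at pH 8, used at once
Reagents that add atoms: dimethylamine CNC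
Why: Reductive amination, in which NaBH(OAc)3 reduces the iminium ion faster than the aldehyde, should deliver the phenolic Mannich base with the aminomethyl group fixed between the two hydroxyls.

Step 4
Reactants: 6 2-[(dimethylamino)methyl]-5-methoxy-4-methylbenzene-1,3-diol; 7 3-methylbut-2-enoic acid
Product: 9 8-[(dimethylamino)methyl]-7-hydroxy-5-methoxy-2,2,6-trimethyl-2,3-dihydro-4H-chromen-4-one, via aryl enone 8 (not isolated)
Conditions: MsOH–P2O5 (10:1 w/w), 60–70 °C; ice, then NaHCO3 to pH 8
Reagents that add atoms: none
Why: In MsOH–P2O5 acid 7 is converted into its mixed anhydride/acylium ion, which acylates the electron-rich ring of N-protonated 6 at the future C-4a (C4–C4a bond), and the resulting ortho-hydroxyaryl enone 8 should close at once by acid-promoted conjugate addition of the neighbouring phenol to the protonated enone (O1–C2 bond). The closest known reaction type is the one-pot Friedel–Crafts acylation/oxa-Michael annulation of resorcinols and phloroglucinols with 3-methylbut-2-enoic acid to 2,2-dimethylchroman-4-ones. The pyranone ring closes in the 6-endo-trig mode onto the tertiary β-carbon, which becomes the gem-dimethyl C-2, and no stereocentre is formed. Site selectivity is structural: the future C-4a is the only ring C–H, and any O-acylated by-product can only funnel to the same carbon by Fries shift. Regioselectivity of ring closure is equally structural, because the second oxygen next to the new ketone is the methyl ether, so only the future O-1 can add. Chemoselectivity rests on the ammonium group, since protonated nitrogen can neither leave as an amine to give a benzylic cation nor be expelled as an iminium ion (retro-Mannich), and P2O5 favours acylation over conjugate C-alkylation by the acid.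

Step 5
Reactants: 1 2-methylbenzene-1,3,5-triol; 10 (2R)-2-methylbutanoic acid
Product: 12 (2R)-2-methyl-1-(2,4,6-trihydroxy-3-methylphenyl)butan-1-one, via acid chloride 11 (not isolated)
Conditions: 10, (COCl)2, cat. DMF, CH2Cl2, 0 °C → rt; then 1, AlCl3, PhNO2–CH2Cl2, 0 °C → rt; ice/aq. HCl
Reagents that add atoms: none
Why: Friedel–Crafts acylation at one of the two equivalent ring positions of 1, run cold so that the α-stereocentre brought in with 10 should be carried through unchanged (no new stereocentre is formed).

Step 6
Reactants: 12 (2R)-2-methyl-1-(2,4,6-trihydroxy-3-methylphenyl)butan-1-one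
Product: 13 (2R)-1-(2,6-dihydroxy-4-methoxy-3-methylphenyl)-2-methylbutan-1-one
Conditions: Me2SO4 (1.0 equiv), K2CO3, acetone, 0 °C → rt
Reagents that add atoms: dimethyl sulfate COS(=O)(=O)OC
Why: The same para-selective Williamson O-methylation as in step 2, the OH para to the acyl group being the most acidic, under conditions too mild to enolise the chelated ketone.

Step 7
Reactants: 9 8-[(dimethylamino)methyl]-7-hydroxy-5-methoxy-2,2,6-trimethyl-2,3-dihydro-4H-chromen-4-one; 13 (2R)-1-(2,6-dihydroxy-4-methoxy-3-methylphenyl)-2-methylbutan-1-one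
Product: 15 8-({2,4-dihydroxy-6-methoxy-5-methyl-3-[(2R)-2-methylbutanoyl]phenyl}methyl)-7-hydroxy-5-methoxy-2,2,6-trimethyl-2,3-dihydro-4H-chromen-4-one, via ortho-quinone methide 14 (not isolated)
Conditions: 13 (1.3 equiv), 1,4-dioxane, 90 °C, N2 sweep
Reagents that add atoms: none
Why: Thermal loss of dimethylamine from the ortho-hydroxybenzylamine (Mannich base) gives ortho-quinone methide 14, and Michael-type Friedel–Crafts addition of the only unsubstituted ring carbon of 13 should form the methylene bridge as the single constitutional outcome under neutral conditions that leave the stereocentre alone.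

Step 8
Reactants: 15 8-({2,4-dihydroxy-6-methoxy-5-methyl-3-[(2R)-2-methylbutanoyl]phenyl}methyl)-7-hydroxy-5-methoxy-2,2,6-trimethyl-2,3-dihydro-4H-chromen-4-one
Product: 16 8-({2,4-dihydroxy-6-methoxy-5-methyl-3-[(2R)-2-methylbutanoyl]phenyl}methyl)-5,7-dihydroxy-2,2,6-trimethyl-2,3-dihydro-4H-chromen-4-one (target)
Conditions: BCl3 (1 M in CH2Cl2, excess), CH2Cl2, −78 → 0 °C; ice/aq. NaHCO3
Reagents that add atoms: none
Why: Chelation-directed ether cleavage, in which boron bridged between the C-4 carbonyl and O-5 activates only that methyl group for chloride attack, while the ring-A methoxy group (para to its ketone, not chelated) should survive at low temperature.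

**Compound list**

1 | 2-methylbenzene-1,3,5-triol (2-methylphloroglucinol) | Cc1c(O)cc(O)cc1O | starting material
2 | N-methyl-N-[(2,4,6-trihydroxy-3-methylphenyl)methylidene]methanaminium chloride | C[N+](C)=Cc1c(O)c(C)c(O)cc1O.[Cl-] | intermediate
3 | 2,4,6-trihydroxy-3-methylbenzaldehyde | O=Cc1c(O)c(C)c(O)cc1O | intermediate
4 | 2,6-dihydroxy-4-methoxy-3-methylbenzaldehyde | O=Cc1c(O)c(C)c(OC)cc1O | intermediate
5 | 2-[(dimethyliminio)methyl]-3-hydroxy-5-methoxy-4-methylphenolate | C[N+](C)=Cc1c(O)c(C)c(OC)cc1[O-] | intermediate
6 | 2-[(dimethylamino)methyl]-5-methoxy-4-methylbenzene-1,3-diol | CN(C)Cc1c(O)c(C)c(OC)cc1O | intermediate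
7 | 3-methylbut-2-enoic acid | CC(C)=CC(=O)O | starting material
8 | 1-{3-[(dimethylamino)methyl]-2,4-dihydroxy-6-methoxy-5-methylphenyl}-3-methylbut-2-en-1-one | CN(C)Cc1c(O)c(C)c(OC)c(C(=O)C=C(C)C)c1O | intermediate
9 | 8-[(dimethylamino)methyl]-7-hydroxy-5-methoxy-2,2,6-trimethyl-2,3-dihydro-4H-chromen-4-one | CN(C)Cc1c(O)c(C)c(OC)c2c1OC(C)(C)CC2=O | intermediate
10 | (2R)-2-methylbutanoic acid | CC[C@@H](C)C(=O)O | starting material
11 | (2R)-2-methylbutanoyl chloride | CC[C@@H](C)C(=O)Cl | intermediate
12 | (2R)-2-methyl-1-(2,4,6-trihydroxy-3-methylphenyl)butan-1-one | CC[C@@H](C)C(=O)c1c(O)c(C)c(O)cc1O | intermediate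
13 | (2R)-1-(2,6-dihydroxy-4-methoxy-3-methylphenyl)-2-methylbutan-1-one | CC[C@@H](C)C(=O)c1c(O)c(C)c(OC)cc1O | intermediate
14 | 5-methoxy-2,2,6-trimethyl-8-methylidene-2,3-dihydro-4H-chromene-4,7(8H)-dione | C=C1C(=O)C(C)=C(OC)C2=C1OC(C)(C)CC2=O | intermediate
15 | 8-({2,4-dihydroxy-6-methoxy-5-methyl-3-[(2R)-2-methylbutanoyl]phenyl}methyl)-7-hydroxy-5-methoxy-2,2,6-trimethyl-2,3-dihydro-4H-chromen-4-one | CC[C@@H](C)C(=O)c1c(O)c(C)c(OC)c(Cc2c(O)c(C)c(OC)c3c2OC(C)(C)CC3=O)c1O | intermediate
16 | 8-({2,4-dihydroxy-6-methoxy-5-methyl-3-[(2R)-2-methylbutanoyl]phenyl}methyl)-5,7-dihydroxy-2,2,6-trimethyl-2,3-dihydro-4H-chromen-4-one | CC[C@@H](C)C(=O)c1c(O)c(C)c(OC)c(Cc2c(O)c(C)c(O)c3c2OC(C)(C)CC3=O)c1O | target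

**Summary**

Total step count: 8.
Longest linear sequence: 6 steps (steps 1, 2, 3, 4, 7, 8; compound 1 to 16).

**Steps most likely to fail**

Step 4 (key step). In the hot superacid the acid 7 may react through its tertiary cation (conjugate C-alkylation leading to a 4,4-dimethyl-dihydrocoumarin) instead of through the acylium ion. The benzylic C–N bond may also ionise, or the ring closure may stay incomplete. The fallback separates acylation from cyclisation and removes the benzylic leaving group. It sets out from 4, which is C-acylated at its only free ring carbon with 3-methylbut-2-enoyl chloride and TiCl4 in CH2Cl2 at low temperature to give 2,6-dihydroxy-4-methoxy-3-methyl-5-(3-methylbut-2-enoyl)benzaldehyde F1. A separate oxa-Michael closure under mild base (NaOAc, EtOH) then gives 7-hydroxy-5-methoxy-2,2,6-trimethyl-4-oxo-3,4-dihydro-2H-chromene-8-carbaldehyde F2. Reductive amination of F2 with dimethylamine and NaBH(OAc)3 comes back to the route at 9.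

Step 5. The configuration may erode by enolisation of the acylium ion (ketene formation) or of the aluminium-bound aryl ketone. The fallback sets the stereocentre by reagent control, never passes through an acyl cation, and also bypasses step 6. It sets out from 4, whose formyl carbon becomes the ketone carbon. Both hydroxyls are protected (MOMCl, i-Pr2NEt) to give 4-methoxy-2,6-bis(methoxymethoxy)-3-methylbenzaldehyde F3. Asymmetric crotylboration with the enantiomer of (E)-crotyldiisopinocampheylborane that gives the anti adduct with (R) configuration at the methyl-bearing carbon (oxidative work-up) gives (1R,2R)-1-[4-methoxy-2,6-bis(methoxymethoxy)-3-methylphenyl]-2-methylbut-3-en-1-ol F4. Hydrogenation of the vinyl group (H2, RhCl(PPh3)3) gives (1R,2R)-1-[4-methoxy-2,6-bis(methoxymethoxy)-3-methylphenyl]-2-methylbutan-1-ol F5. Buffered Dess–Martin oxidation removes the carbinol centre and gives (2R)-1-[4-methoxy-2,6-bis(methoxymethoxy)-3-methylphenyl]-2-methylbutan-1-one F6. Removal of the acetals (HCl, MeOH, rt) comes back to the route at 13.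

Step 7. Thermal release of the ortho-quinone methide may be slow, so that it dimerises, re-adds the liberated amine, or the ketone epimerises on prolonged heating. The fallback changes the activation from thermal to alkylative. It sets out from 9, which is N-methylated with iodomethane (acetone, rt) to give {[7-hydroxy-5-methoxy-2,2,6-trimethyl-4-oxo-3,4-dihydro-2H-chromen-8-yl]methyl}trimethylammonium iodide F7. With 13 and NaHCO3 in aqueous acetonitrile at room temperature, E1cB elimination should release 14, and its capture by 13 comes back to the route at 15.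

**Further compounds**

F1 | step 4 | 2,6-dihydroxy-4-methoxy-3-methyl-5-(3-methylbut-2-enoyl)benzaldehyde | O=Cc1c(O)c(C)c(OC)c(C(=O)C=C(C)C)c1O
F2 | step 4 | 7-hydroxy-5-methoxy-2,2,6-trimethyl-4-oxo-3,4-dihydro-2H-chromene-8-carbaldehyde | O=Cc1c(O)c(C)c(OC)c2c1OC(C)(C)CC2=O
F3 | step 5 | 4-methoxy-2,6-bis(methoxymethoxy)-3-methylbenzaldehyde | O=Cc1c(OCOC)c(C)c(OC)cc1OCOC
F4 | step 5 | (1R,2R)-1-[4-methoxy-2,6-bis(methoxymethoxy)-3-methylphenyl]-2-methylbut-3-en-1-ol | C=C[C@@H](C)[C@@H](O)c1c(OCOC)c(C)c(OC)cc1OCOC
F5 | step 5 | (1R,2R)-1-[4-methoxy-2,6-bis(methoxymethoxy)-3-methylphenyl]-2-methylbutan-1-ol | CC[C@@H](C)[C@@H](O)c1c(OCOC)c(C)c(OC)cc1OCOC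
F6 | step 5 | (2R)-1-[4-methoxy-2,6-bis(methoxymethoxy)-3-methylphenyl]-2-methylbutan-1-one | CC[C@@H](C)C(=O)c1c(OCOC)c(C)c(OC)cc1OCOC
F7 | step 7 | {[7-hydroxy-5-methoxy-2,2,6-trimethyl-4-oxo-3,4-dihydro-2H-chromen-8-yl]methyl}trimethylammonium iodide | C[N+](C)(C)Cc1c(O)c(C)c(OC)c2c1OC(C)(C)CC2=O.[I-]
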